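**Plan**

- Numbering: hydrindane C1–C7a, C8 is the linking CH2, ring A is primed. Ring A (C1'–C6') carries a secondary bromide at C4' next to the gem-dimethyl carbon C3' and a tertiary acetate at C1', with the CH2 group C2' between C1' and C3'. That is the pattern left when Br+ adds to a Me2C=CH terminus, an alkene CH2 attacks C3' and an oxygen nucleophile is taken up at C1', so ring A is cut at C2'–C3' together with C4'–Br and C1'–OAc.
- Further cuts: C8–C1' (Negishi coupling), C1–C2 (radical 5-exo closure), C3a–C3 (enolate alkylation), C7a–C1 (conjugate addition), C3a=C7a (ring-closing metathesis) and C4–C3a (Grignard addition), back to (R)-linalool.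
- Forward: the six-membered ring of the hydrindane is made first as a cyclohexenone, the five-membered ring is closed onto it, the 1,5-diene side chain is attached, and ring A is closed last.
- Stereochemistry: C7 comes from (R)-linalool; C7a from alkoxide-directed conjugate addition; C3a from enolate alkylation anti to the new vinyl group; C1 from the chair-like radical closure; C4 from equatorial hydride delivery followed by SN2 inversion with bromide; C4' and C1' from the key step, after which the wanted ring A isomer is separated from its diastereomers.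

Key step: step 14

Assumption: the ring A stereocentres formed in step 14 are too far from the hydrindane to be steered by it, so the route relies on preparative HPLC to separate the ring A diastereomers; 2-chloroethyl triflate is taken as purchasable.

Step 1
Reactants: 1 (R)-linalool
Product: 3 (5R)-5-ethenyl-5-methyloxolan-2-ol (lactol; both anomers), via ozonide 2 (not isolated)
Conditions: O3 (1.0 equiv), CH2Cl2, −78 °C; then Me2S, −78 °C to rt
Reagents that add atoms: ozone, [O-][O+]=O
Why: Ozonolysis with reductive work-up: one equivalent of ozone is taken up by the electron-rich trisubstituted alkene much faster than by the monosubstituted vinyl group, the released hydroxy aldehyde closes to the five-membered lactol, and the carbinol stereocentre (the later C7) is not touched.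

Step 2
Reactants: 3 (5R)-5-ethenyl-5-methyloxolan-2-ol; 4 isopropenylmagnesium bromide
Product: 5 (6R)-2,6-dimethylocta-1,7-diene-3,6-diol (both C3 epimers)
Conditions: 4 (3 equiv), THF, 0 °C to rt; aq NH4Cl
Reagents that add atoms: none
Why: Grignard addition to the open hydroxy-aldehyde form of the lactol (the first equivalent of 4 deprotonates it) brings in C3a with its methyl group, and the new carbinol centre forms without control, which does not matter because it is oxidized in step 3.

Step 3
Reactants: 5 (6R)-2,6-dimethylocta-1,7-diene-3,6-diol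
Product: 6 (6R)-6-hydroxy-2,6-dimethylocta-1,7-dien-3-one
Conditions: MnO2 (15 equiv), CH2Cl2, rt
Reagents that add atoms: none
Why: Allylic oxidation with MnO2 converts the secondary allylic alcohol into the enone and leaves the tertiary allylic alcohol alone because it has no carbinol hydrogen.

Step 4
Reactants: 6 (6R)-6-hydroxy-2,6-dimethylocta-1,7-dien-3-one
Product: 7 (4R)-4-hydroxy-2,4-dimethylcyclohex-2-en-1-one
Conditions: second-generation Grubbs catalyst (5 mol%), CH2Cl2 (0.01 M), 40 °C
Reagents that add atoms: none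
Why: Ring-closing metathesis of the two terminal alkenes forms the six-membered ring as a 2-methylcyclohexenone with loss of ethene and does not involve the stereocentre.

Step 5
Reactants: 7 (4R)-4-hydroxy-2,4-dimethylcyclohex-2-en-1-one; 8 vinylmagnesium bromide
Product: 10 (3S,4R)-2,4-dimethyl-1,4-bis(trimethylsilyloxy)-3-vinylcyclohex-1-ene (vinyl cis to the C4 silyloxy group), via magnesium enolate 9 (not isolated)
Conditions: 8 (3.5 equiv), THF, −78 to 0 °C; then Me3SiCl, Et3N, −78 °C to rt
Reagents that add atoms: chlorotrimethylsilane, C[Si](C)(C)Cl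
Why: Alkoxide-directed conjugate addition of a Grignard reagent: the magnesium alkoxide formed first at the carbinol carbon binds the reagent and delivers the vinyl group to the β-carbon (the later C7a) on its own face, so vinyl ends cis to the oxygen, and chlorotrimethylsilane then traps the enolate regiospecifically as the silyl enol ether and caps the alkoxide.

Step 6
Reactants: 10 (3S,4R)-2,4-dimethyl-1,4-bis(trimethylsilyloxy)-3-vinylcyclohex-1-ene; 11 2-chloroethyl trifluoromethanesulfonate
Product: 13 (2S,3S,4R)-2-(2-chloroethyl)-2,4-dimethyl-4-(trimethylsilyloxy)-3-vinylcyclohexan-1-one (chloroethyl trans to vinyl), via lithium enolate 12 (not isolated)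
Conditions: MeLi (1.05 equiv), THF, 0 °C to rt; then 11, −78 to −30 °C
Reagents that add atoms: none
Why: Enolate alkylation: MeLi cleaves only the silyl enol ether to the regiodefined lithium enolate, which is C-alkylated by the primary triflate (triflate leaves far faster than chloride) on the face opposite the neighbouring vinyl group, so the quaternary centre (the later C3a) forms with the chloroethyl arm trans to vinyl.

Step 7
Reactants: 13 (2S,3S,4R)-2-(2-chloroethyl)-2,4-dimethyl-4-(trimethylsilyloxy)-3-vinylcyclohexan-1-one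
Product: 14 (2S,3S,4R)-2-(2-iodoethyl)-2,4-dimethyl-4-(trimethylsilyloxy)-3-vinylcyclohexan-1-one
Conditions: NaI, butan-2-one, 80 °C
Reagents that add atoms: sodium iodide, [Na+].[I-]
Why: Finkelstein halide exchange (SN2 at the unhindered primary carbon, driven by precipitation of NaCl) provides the iodide needed for atom transfer without touching the ketone or the silyl ether.

Step 8
Reactants: 14 (2S,3S,4R)-2-(2-iodoethyl)-2,4-dimethyl-4-(trimethylsilyloxy)-3-vinylcyclohexan-1-one
Product: 15 (1R,3aS,7R,7aS)-1-(iodomethyl)-3a,7-dimethyl-7-(trimethylsilyloxy)octahydro-4H-inden-4-one (trans-fused; CH2I and H-7a on one face; C3a methyl and C7 oxygen on the other)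
Conditions: (Bu3Sn)2 (10 mol%), hν (sunlamp), PhH (0.3 M), 80 °C
Reagents that add atoms: none
Why: Iodine atom-transfer radical cyclization: the primary C2 radical closes 5-exo onto the vinyl group through a chair-like transition state in which both arms sit equatorial on the cyclohexanone, which gives the trans ring fusion and places the new CH2 group (C8) on the face of H-7a, away from the axial C3a methyl and C7 silyloxy groups, and the resulting primary radical takes iodine from 14 to carry the chain.

Step 9
Reactants: 16 6-methylhept-5-en-2-one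
Product: 17 6-methylhepta-1,5-dien-2-yl trifluoromethanesulfonate
Conditions: LiN(i-Pr)2, THF, −78 °C; then PhNTf2, −78 °C to rt
Reagents that add atoms: N-phenylbis(trifluoromethanesulfonimide), O=S(=O)(N(c1ccccc1)S(=O)(=O)C(F)(F)F)C(F)(F)F
Why: Enol triflate formation: kinetic deprotonation of the methyl ketone at the methyl group and O-sulfonylation of the enolate give the terminal alkenyl triflate, and no stereocentre is involved.

Step 10
Reactants: 15 (1R,3aS,7R,7aS)-1-(iodomethyl)-3a,7-dimethyl-7-(trimethylsilyloxy)octahydro-4H-inden-4-one; 17 6-methylhepta-1,5-dien-2-yl trifluoromethanesulfonate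
Product: 19 (1S,3aS,7R,7aS)-3a,7-dimethyl-1-(6-methyl-2-methylidenehept-5-en-1-yl)-7-(trimethylsilyloxy)octahydro-4H-inden-4-one, via alkylzinc iodide 18 (not isolated)
Conditions: Zn dust, LiCl, THF, 40 °C; then 17, Pd(PPh3)4 (5 mol%), THF, 50 °C
Reagents that add atoms: none
Why: Negishi coupling: zinc inserts into the primary C–I bond in the presence of LiCl without touching the ketone, and Pd(PPh3)4 couples the alkylzinc iodide with the alkenyl triflate to join C8 to C1' and install the 1,1-disubstituted alkene, with no change at any stereocentre.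

Step 11
Reactants: 19 (1S,3aS,7R,7aS)-3a,7-dimethyl-1-(6-methyl-2-methylidenehept-5-en-1-yl)-7-(trimethylsilyloxy)octahydro-4H-inden-4-one
Product: 20 (1S,3aS,4R,7R,7aS)-3a,7-dimethyl-1-(6-methyl-2-methylidenehept-5-en-1-yl)-7-(trimethylsilyloxy)octahydro-1H-inden-4-ol (axial C4 hydroxyl trans to the C3a methyl)
Conditions: LiBH(s-Bu)3, THF, −78 °C; aq NH4Cl
Reagents that add atoms: none
Why: Hindered-hydride reduction: the bulky borohydride approaches the C4 carbonyl from the equatorial side, away from the axial hydrogens at C6 and C7a, and so should give the axial alcohol trans to the C3a methyl group, as is usual for bulky hydrides on cyclohexanones.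

Step 12
Reactants: 20 (1S,3aS,4R,7R,7aS)-3a,7-dimethyl-1-(6-methyl-2-methylidenehept-5-en-1-yl)-7-(trimethylsilyloxy)octahydro-1H-inden-4-ol
Product: 22 (1S,3aS,4S,7R,7aS)-4-bromo-3a,7-dimethyl-1-(6-methyl-2-methylidenehept-5-en-1-yl)octahydro-1H-inden-7-ol, via silyl ether bromide 21 (not isolated)
Conditions: CBr4, PPh3, pyridine, PhMe, 0 to 60 °C; then 1 M HCl, THF, rt
Reagents that add atoms: carbon tetrabromide, BrC(Br)(Br)Br
Why: Appel reaction: the oxyphosphonium ion of the axial alcohol is displaced by bromide with inversion (SN2), which puts bromine equatorial and cis to the C3a methyl group, the silyl ether having been kept until here so that the C7 oxygen cannot attack C4 across the ring; dilute acid then cleaves the tertiary trimethylsilyl ether.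

Step 13
Reactants: 22 (1S,3aS,4S,7R,7aS)-4-bromo-3a,7-dimethyl-1-(6-methyl-2-methylidenehept-5-en-1-yl)octahydro-1H-inden-7-ol
Product: 23 (1S,3aS,4S,7R,7aS)-4-bromo-3a,7-dimethyl-1-(6-methyl-2-methylidenehept-5-en-1-yl)octahydro-1H-inden-7-yl trifluoroacetate
Conditions: (CF3CO)2O, pyridine, DMAP (cat.), CH2Cl2, 0 °C
Reagents that add atoms: trifluoroacetic anhydride, O=C(OC(=O)C(F)(F)F)C(F)(F)F
Why: Acylation of the hindered tertiary alcohol by the very reactive anhydride gives a trifluoroacetate, chosen because its oxygen, unlike that of a free alcohol or a silyl ether, cannot trap the C1' cation of step 14 and because it can later be removed without harm to a tertiary acetate.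

Step 14
Reactants: 23 (1S,3aS,4S,7R,7aS)-4-bromo-3a,7-dimethyl-1-(6-methyl-2-methylidenehept-5-en-1-yl)octahydro-1H-inden-7-yl trifluoroacetate; 24 acetic acid
Product: 25 (1S,4S)-4-bromo-1-{[(1S,3aS,4S,7R,7aS)-4-bromo-3a,7-dimethyl-7-(trifluoroacetoxy)octahydro-1H-inden-1-yl]methyl}-3,3-dimethylcyclohexyl acetate
Conditions: Et2SBr·SbCl5Br (1.1 equiv), 24 (20 equiv), MeNO2, −25 °C, 5 min; aq NaHCO3/Na2SO3; preparative HPLC
Reagents that add atoms: bromodiethylsulfonium bromopentachloroantimonate (Et2SBr·SbCl5Br), CC[S+](Br)CC.Cl[Sb-](Cl)(Cl)(Cl)(Cl)Br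
Why: Et2SBr·SbCl5Br should pass Br+ to the more electron-rich trisubstituted C4'=C3' alkene, the CH2 terminus C2' of the 1,1-disubstituted alkene then opens the bromonium ion at the tertiary carbon C3' anti to bromine, and the tertiary C1' cation is trapped by acetic acid (24) before it loses a proton; this is a bromonium-induced cation–olefin cyclization of a 1,5-diene, here ended by an external carboxylic acid as in proton- or mercury-initiated closures. Ring A closes in a 6-endo fashion with respect to both alkenes through a chair transition state that leaves bromine equatorial. C4' is set by the face of the alkene that accepts bromine, which the distant hydrindane cannot bias, so both C4' configurations are expected and 25 is separated from its ring A diastereomers by HPLC. C1' is set when acetic acid enters the chair cation on its axial face, cis to bromine, the path that lets the bulky C8 substituent stay equatorial and clear of the axial C3' methyl group. The step needs the trisubstituted alkene to react before the 1,1-disubstituted one, which its higher substitution secures, and it needs an external oxygen to win over the C7 oxygen, which is secured by masking C7–OH as the non-nucleophilic trifluoroacetate; the secondary C4 bromide does not take part.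

Step 15
Reactants: 25 (1S,4S)-4-bromo-1-{[(1S,3aS,4S,7R,7aS)-4-bromo-3a,7-dimethyl-7-(trifluoroacetoxy)octahydro-1H-inden-1-yl]methyl}-3,3-dimethylcyclohexyl acetate
Product: 26 (1S,4S)-4-bromo-1-{[(1S,3aS,4S,7R,7aS)-4-bromo-7-hydroxy-3a,7-dimethyloctahydro-1H-inden-1-yl]methyl}-3,3-dimethylcyclohexyl acetate (CNP0221847.1)
Conditions: K2CO3 (0.2 equiv), MeOH, 0 °C
Reagents that add atoms: none
Why: Base-catalysed methanolysis (transesterification) cleaves the activated trifluoroacetate within minutes at 0 °C, conditions under which the hindered tertiary acetate and the two secondary bromides should be stable, and no stereocentre is affected.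

**Compound list**

1 | (R)-linalool, (3R)-3,7-dimethylocta-1,6-dien-3-ol | CC(C)=CCC[C@@](C)(O)C=C | starting material
2 | 5-[(3R)-3-hydroxy-3-methylpent-4-en-1-yl]-3,3-dimethyl-1,2,4-trioxolane (ozonide) | CC1(C)OOC(CC[C@@](C)(O)C=C)O1 | intermediate (not isolated)
3 | (5R)-5-ethenyl-5-methyloxolan-2-ol (lactol, both anomers) | OC1CC[C@](C)(C=C)O1 | intermediate
4 | isopropenylmagnesium bromide | C=C(C)[Mg]Br | starting material
5 | (6R)-2,6-dimethylocta-1,7-diene-3,6-diol (both C3 epimers) | C=C(C)C(O)CC[C@@](C)(O)C=C | intermediate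
6 | (6R)-6-hydroxy-2,6-dimethylocta-1,7-dien-3-one | C=C(C)C(=O)CC[C@@](C)(O)C=C | intermediate
7 | (4R)-4-hydroxy-2,4-dimethylcyclohex-2-en-1-one | CC1=C[C@](C)(O)CCC1=O | intermediate
8 | vinylmagnesium bromide | C=C[Mg]Br | starting material
9 | bis(bromomagnesium) enolate–alkoxide of (3S,4R)-4-hydroxy-2,4-dimethyl-3-vinylcyclohexanone | Br[Mg]OC1=C(C)[C@H](C=C)[C@](C)(O[Mg]Br)CC1 | intermediate (not isolated)
10 | (3S,4R)-2,4-dimethyl-1,4-bis(trimethylsilyloxy)-3-vinylcyclohex-1-ene (vinyl cis to the C4 silyloxy group) | C[Si](C)(C)OC1=C(C)[C@H](C=C)[C@](C)(O[Si](C)(C)C)CC1 | intermediate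
11 | 2-chloroethyl trifluoromethanesulfonate | ClCCOS(=O)(=O)C(F)(F)F | starting material
12 | lithium enolate, lithium (3S,4R)-2,4-dimethyl-4-(trimethylsilyloxy)-3-vinylcyclohex-1-en-1-olate | [Li]OC1=C(C)[C@H](C=C)[C@](C)(O[Si](C)(C)C)CC1 | intermediate (not isolated)
13 | (2S,3S,4R)-2-(2-chloroethyl)-2,4-dimethyl-4-(trimethylsilyloxy)-3-vinylcyclohexan-1-one | O=C1CC[C@@](C)(O[Si](C)(C)C)[C@@H](C=C)[C@]1(C)CCCl | intermediate
14 | (2S,3S,4R)-2-(2-iodoethyl)-2,4-dimethyl-4-(trimethylsilyloxy)-3-vinylcyclohexan-1-one | O=C1CC[C@@](C)(O[Si](C)(C)C)[C@@H](C=C)[C@]1(C)CCI | intermediate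
15 | (1R,3aS,7R,7aS)-1-(iodomethyl)-3a,7-dimethyl-7-(trimethylsilyloxy)octahydro-4H-inden-4-one | IC[C@@H]1CC[C@]2(C)C(=O)CC[C@@](C)(O[Si](C)(C)C)[C@@H]12 | intermediate
16 | 6-methylhept-5-en-2-one | CC(=O)CCC=C(C)C | starting material
17 | 6-methylhepta-1,5-dien-2-yl trifluoromethanesulfonate | C=C(OS(=O)(=O)C(F)(F)F)CCC=C(C)C | intermediate
18 | alkylzinc iodide, {[(1R,3aS,7R,7aS)-3a,7-dimethyl-4-oxo-7-(trimethylsilyloxy)octahydro-1H-inden-1-yl]methyl}zinc iodide | I[Zn]C[C@@H]1CC[C@]2(C)C(=O)CC[C@@](C)(O[Si](C)(C)C)[C@@H]12 | intermediate (not isolated)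
19 | (1S,3aS,7R,7aS)-3a,7-dimethyl-1-(6-methyl-2-methylidenehept-5-en-1-yl)-7-(trimethylsilyloxy)octahydro-4H-inden-4-one | C=C(C[C@@H]1CC[C@]2(C)C(=O)CC[C@@](C)(O[Si](C)(C)C)[C@@H]12)CCC=C(C)C | intermediate
20 | (1S,3aS,4R,7R,7aS)-3a,7-dimethyl-1-(6-methyl-2-methylidenehept-5-en-1-yl)-7-(trimethylsilyloxy)octahydro-1H-inden-4-ol | C=C(C[C@@H]1CC[C@]2(C)[C@H](O)CC[C@@](C)(O[Si](C)(C)C)[C@@H]12)CCC=C(C)C | intermediate
21 | [(1S,3aS,4S,7R,7aS)-4-bromo-3a,7-dimethyl-1-(6-methyl-2-methylidenehept-5-en-1-yl)octahydro-1H-inden-7-yl]oxy(trimethyl)silane | C=C(C[C@@H]1CC[C@]2(C)[C@@H](Br)CC[C@@](C)(O[Si](C)(C)C)[C@@H]12)CCC=C(C)C | intermediate (not isolated)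
22 | (1S,3aS,4S,7R,7aS)-4-bromo-3a,7-dimethyl-1-(6-methyl-2-methylidenehept-5-en-1-yl)octahydro-1H-inden-7-ol | C=C(C[C@@H]1CC[C@]2(C)[C@@H](Br)CC[C@@](C)(O)[C@@H]12)CCC=C(C)C | intermediate
23 | (1S,3aS,4S,7R,7aS)-4-bromo-3a,7-dimethyl-1-(6-methyl-2-methylidenehept-5-en-1-yl)octahydro-1H-inden-7-yl trifluoroacetate | C=C(C[C@@H]1CC[C@]2(C)[C@@H](Br)CC[C@@](C)(OC(=O)C(F)(F)F)[C@@H]12)CCC=C(C)C | intermediate
24 | acetic acid | CC(=O)O | starting material
25 | (1S,4S)-4-bromo-1-{[(1S,3aS,4S,7R,7aS)-4-bromo-3a,7-dimethyl-7-(trifluoroacetoxy)octahydro-1H-inden-1-yl]methyl}-3,3-dimethylcyclohexyl acetate | CC(=O)O[C@]1(C[C@@H]2CC[C@]3(C)[C@@H](Br)CC[C@@](C)(OC(=O)C(F)(F)F)[C@@H]23)CC[C@H](Br)C(C)(C)C1 | intermediate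
26 | (1S,4S)-4-bromo-1-{[(1S,3aS,4S,7R,7aS)-4-bromo-7-hydroxy-3a,7-dimethyloctahydro-1H-inden-1-yl]methyl}-3,3-dimethylcyclohexyl acetate | CC(=O)O[C@]1(C[C@@H]2CC[C@]3(C)[C@@H](Br)CC[C@@](C)(O)[C@@H]23)CC[C@H](Br)C(C)(C)C1 | target

**Step count**

Total step count: 15. Longest linear sequence: 14 steps (steps 1–8 and 10–15).

**Steps most likely to fail**

Step 14. The tertiary C1' cation may lose a proton faster than acetic acid captures it. Acetic acid may also enter from the equatorial side, which is the common course when such cations are trapped and would give the C1' epimer. The face of bromination is not controlled. Fallback: 23 is cyclized with Et2SBr·SbCl5Br in MeNO2 without acetic acid, so that proton loss is the intended ending and gives the ring A bromocyclohexene F1 (with its double-bond isomers). Mukaiyama hydration (Co(acac)2, PhSiH3, O2, i-PrOH) places a hydroxyl group on the tertiary carbon C1' of every isomer and gives the tertiary alcohol F2. Acetylation (Ac2O, Bi(OTf)3) returns to 25.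

Step 12. Substitution at the neopentylic C4 may be outrun by elimination toward C5, by migration of the C3a methyl group, or by attack of the C7 oxygen across the ring. Fallback: ketone 19 is reduced with NaBH4, which attacks axially and gives the equatorial alcohol F3 (the C4 epimer of 20). This is converted with quinoline-8-sulfonyl chloride into the quinoline-8-sulfonate F4. TiBr4 then replaces the chelating sulfonate by bromide from the front side with retention, and acidic work-up removes the silyl group, so the route is rejoined at 22.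

Step 8. The atom-transfer chain may break down because closure to the strained trans-fused ring is slow compared with reduction or elimination of the radical. Fallback: 14 is treated with LiN(i-Pr)2 to mask the ketone as the lithium enolate F5, and t-BuLi exchanges the primary iodide. The resulting 5-hexenyllithium closes by 5-exo carbolithiation on warming to the organolithium F6. Transmetalation with ZnBr2 and coupling with 17 under Pd(PPh3)4 give 19 after protonation of the enolate on work-up.

Further compounds
F1 | step 14 | (1S,3aS,4S,7R,7aS)-4-bromo-1-{[(4S)-4-bromo-5,5-dimethylcyclohex-1-en-1-yl]methyl}-3a,7-dimethyloctahydro-1H-inden-7-yl trifluoroacetate | C(C1=CC[C@H](Br)C(C)(C)C1)[C@@H]2CC[C@]3(C)[C@@H](Br)CC[C@@](C)(OC(=O)C(F)(F)F)[C@@H]23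
F2 | step 14 | (1S,3aS,4S,7R,7aS)-4-bromo-1-{[(1S,4S)-4-bromo-1-hydroxy-3,3-dimethylcyclohexyl]methyl}-3a,7-dimethyloctahydro-1H-inden-7-yl trifluoroacetate | O[C@]1(C[C@@H]2CC[C@]3(C)[C@@H](Br)CC[C@@](C)(OC(=O)C(F)(F)F)[C@@H]23)CC[C@H](Br)C(C)(C)C1
F3 | step 12 | (1S,3aS,4S,7R,7aS)-3a,7-dimethyl-1-(6-methyl-2-methylidenehept-5-en-1-yl)-7-(trimethylsilyloxy)octahydro-1H-inden-4-ol (equatorial alcohol) | C=C(C[C@@H]1CC[C@]2(C)[C@@H](O)CC[C@@](C)(O[Si](C)(C)C)[C@@H]12)CCC=C(C)C
F4 | step 12 | (1S,3aS,4S,7R,7aS)-3a,7-dimethyl-1-(6-methyl-2-methylidenehept-5-en-1-yl)-7-(trimethylsilyloxy)octahydro-1H-inden-4-yl quinoline-8-sulfonate | C=C(C[C@@H]1CC[C@]2(C)[C@@H](OS(=O)(=O)c3cccc4cccnc34)CC[C@@](C)(O[Si](C)(C)C)[C@@H]12)CCC=C(C)C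
F5 | step 8 | lithium (4R,5S,6S)-6-(2-iodoethyl)-4,6-dimethyl-4-(trimethylsilyloxy)-5-vinylcyclohex-1-en-1-olate | [Li]OC1=CC[C@@](C)(O[Si](C)(C)C)[C@@H](C=C)[C@]1(C)CCI
F6 | step 8 | {[(1R,3aS,7R,7aS)-4-(lithiooxy)-3a,7-dimethyl-7-(trimethylsilyloxy)-2,3,3a,6,7,7a-hexahydro-1H-inden-1-yl]methyl}lithium | [Li]C[C@@H]1CC[C@]2(C)C(O[Li])=CC[C@@](C)(O[Si](C)(C)C)[C@@H]12
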